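**Retrosynthetic overview**

1. Chain atoms are numbered C1 (benzylic) to C17. Hansfordiol G (19) ⇐ removal of two aryl mesylates and one TBS ether ⇐ Lindlar semi-hydrogenation of the C8≡C9 alkyne 16.
2. Key disconnection C5–C6 of 16: mixed Kolbe electrolysis (anodic double decarboxylation, radical–radical coupling) of the free acids 9 (C13, supplies C6–C17) and 15 (C12, supplies C1–C5 and the ring), with CO2 and H2 as the only other products.
3. Enabling feature: C5 and C6 are unbranched CH2 carbons in the middle of the (CH2)7 tether, each flanked only by CH2, with no heteroatom, branch or π-bond on or next to them (the C8–C9 unsaturation is one CH2 away from C6, the benzene ring five carbons from C5, the carbinol C15 nine atoms from C6). Each is therefore the site of an unstabilised primary radical that couples instead of being oxidised further; the alkene is carried as an alkyne and the resorcinol as its bis-mesylate so that the anodic step is clean.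
4. Acid 9: (S)-1,2-epoxybutane (sets C15) plus 4-chlorobutyl Grignard (C13–C14 bond), then alkylation of the pent-4-ynoic acid dianion (C9–C10 bond). Acid 15: 3,5-dihydroxybenzaldehyde → bis-mesylate → Wittig with the (4-carboxybutyl)phosphonium ylide → hydrogenation.
5. Rings: none is formed; the benzene ring is bought with 10 and only its oxygen substituents change.

Key step: step 8

Remark: the Wittig product 14 is carried on as its alkene-isomer mixture, because both isomers converge in step 7.

**Route**

Step 1
Reactants: 1 1-bromo-4-chlorobutane; 2 (S)-1,2-epoxybutane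
Product: 4 (S)-8-chlorooctan-3-ol, via 4-chlorobutylmagnesium bromide 3 (not isolated)
Conditions: Mg, THF, rt; then CuI (10 mol%), 2, −30 → 0 °C; aq. NH4Cl
Reagents that add atoms: none
Why: Chemoselective Mg insertion into the C–Br bond followed by Cu(I)-catalysed Grignard opening of the epoxide at its unsubstituted CH2 (SN2) should give the chloro alcohol, and since no bond to the stereocentre is broken the (S) configuration of 2 is carried unchanged into what becomes C15.

Step 2
Reactants: 4 (S)-8-chlorooctan-3-ol
Product: 5 (S)-tert-butyl[(8-chlorooctan-3-yl)oxy]dimethylsilane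
Conditions: TBSCl, imidazole, DMF, rt
Reagents that add atoms: tert-butyldimethylsilyl chloride, CC(C)(C)[Si](C)(C)Cl
Why: Standard imidazole-promoted silylation of a secondary alcohol should give the TBS ether, which masks the acidic OH for the acetylide alkylation and leaves the stereocentre untouched.

Step 3
Reactants: 5 (S)-tert-butyl[(8-chlorooctan-3-yl)oxy]dimethylsilane
Product: 6 (S)-tert-butyl[(8-iodooctan-3-yl)oxy]dimethylsilane
Conditions: NaI, 2-butanone, 80 °C
Reagents that add atoms: sodium iodide, [Na+].[I-]
Why: Finkelstein halide exchange at the primary carbon, driven by precipitation of NaCl, should give the more reactive iodide without affecting the silyl ether.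

Step 4
Reactants: 6 (S)-tert-butyl[(8-iodooctan-3-yl)oxy]dimethylsilane; 7 pent-4-ynoic acid
Product: 9 (S)-11-[(tert-butyldimethylsilyl)oxy]tridec-4-ynoic acid, via dilithium pent-4-ynoate acetylide 8 (not isolated)
Conditions: 7 (1.5 equiv), n-BuLi (2.05 equiv per 7), THF/DMPU, −78 → 0 °C; then 6, 0 °C → rt; cold 1 M HCl to pH 3
Reagents that add atoms: none
Why: Double deprotonation of 7 (CO2H, then the sp C–H) gives the carboxylate–acetylide dianion 8, whose far more nucleophilic acetylide carbon should displace the primary iodide of 6 (SN2 acetylide alkylation in a dipolar co-solvent), with the silyl ether and the stereocentre inert.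

Step 5
Reactants: 10 3,5-dihydroxybenzaldehyde
Product: 11 5-formyl-1,3-phenylene dimethanesulfonate
Conditions: MsCl, Et3N, CH2Cl2/THF, 0 °C
Reagents that add atoms: methanesulfonyl chloride, CS(=O)(=O)Cl
Why: Sulfonylation of both phenols should give the bis-mesylate, which protects the phenols and turns the electron-rich resorcinol ring into an electron-poor arene that can pass through an anodic step.

Step 6
Reactants: 11 5-formyl-1,3-phenylene dimethanesulfonate; 12 (4-carboxybutyl)triphenylphosphonium bromide
Product: 14 6-[3,5-bis(methylsulfonyloxy)phenyl]hex-5-enoic acid (Z/E mixture), via sodium 5-(triphenylphosphoranylidene)pentanoate 13 (not isolated)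
Conditions: 12, NaHMDS (1.95 equiv), THF, 0 °C; then 11, −78 °C → rt; 1 M HCl work-up
Reagents that add atoms: none
Why: Wittig olefination with the preformed non-stabilised carboxylate ylide should add to the electron-poor aldehyde at −78 °C faster than any base-induced attack on the mesylates (no free amide base remains), and the alkene geometry is irrelevant because the double bond is hydrogenated next.

Step 7
Reactants: 14 6-[3,5-bis(methylsulfonyloxy)phenyl]hex-5-enoic acid (Z/E mixture)
Product: 15 6-[3,5-bis(methylsulfonyloxy)phenyl]hexanoic acid
Conditions: H2 (1 atm), 10% Pd/C, EtOAc, rt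
Reagents that add atoms: none
Why: Heterogeneous catalytic hydrogenation of the styrene-type double bond should proceed at rt, where aryl mesylates are inert to Pd/H2.

Step 8
Reactants: 9 (S)-11-[(tert-butyldimethylsilyl)oxy]tridec-4-ynoic acid; 15 6-[3,5-bis(methylsulfonyloxy)phenyl]hexanoic acid
Product: 16 5-[(15S)-15-[(tert-butyldimethylsilyl)oxy]heptadec-8-yn-1-yl]-1,3-phenylene dimethanesulfonate
Conditions: 9 (1 equiv), 15 (3 equiv), KOH (5 mol% of total acid), MeOH, undivided cell, smooth Pt anode/steel cathode, ca. 0.3 A cm−2, 20–30 °C, stopped when the solution reaches pH ≈ 8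
Reagents that add atoms: none
Why: At the Pt anode above the critical potential the two carboxylates are oxidised within the adsorbed carboxylate layer to acyloxy radicals that lose CO2 at once, and the resulting primary radicals (the homopropargylic C6 radical from 9 and the 5-arylpentyl C5 radical from 15) should combine at the electrode surface to form the C5–C6 bond, while the cathode only turns acid protons into H2. This is a mixed Kolbe electrolysis, whose closest precedent is the cross-coupling of long-chain alkenoic and alkynoic acids with ω-functionalised co-acids for pheromone and lipid chains. No ring is closed and no stereocentre is formed; C15 sits nine atoms from the radical centre as a silyl ether and is not touched. Radical coupling must beat further oxidation to the cation, which is secured by both radicals being unbranched primary ones without an α-heteroatom or α-π-substituent and by the classical regime (smooth Pt, methanol, weakly acidic partly neutralised medium, high current density). The ring and the unsaturation must survive: the two mesylates should raise the oxidation potential of the arene above the working potential (a free or alkylated resorcinol would be oxidised first), and the C8≡C9 alkyne stands in for the Z-alkene because a homoallyl radical could scramble the geometry through reversible 3-exo closure to a cyclopropylcarbinyl radical, whereas the homopropargyl radical has no geometry to lose. Cross- versus homo-coupling is statistical, so the achiral acid 15 is used in excess, and the three products, carrying zero (dimer of 9), two (16) and four (dimer of 15) sulfonate groups, should separate easily on silica.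

Step 9
Reactants: 16 5-[(15S)-15-[(tert-butyldimethylsilyl)oxy]heptadec-8-yn-1-yl]-1,3-phenylene dimethanesulfonate
Product: 17 5-[(8Z,15S)-15-[(tert-butyldimethylsilyl)oxy]heptadec-8-en-1-yl]-1,3-phenylene dimethanesulfonate
Conditions: H2 (1 atm), Lindlar catalyst (Pd/CaCO3, Pb-poisoned), quinoline, EtOAc, rt, stopped after 1 equiv H2
Reagents that add atoms: none
Why: Lindlar semi-hydrogenation delivers both hydrogens syn on the poisoned Pd surface, so the internal dialkyl alkyne should give the (8Z)-alkene without over-reduction, and the S(VI) mesylates and the silyl ether neither poison the catalyst nor react.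

Step 10
Reactants: 17 5-[(8Z,15S)-15-[(tert-butyldimethylsilyl)oxy]heptadec-8-en-1-yl]-1,3-phenylene dimethanesulfonate
Product: 19 Hansfordiol G [5-[(8Z,15S)-15-hydroxyheptadec-8-en-1-yl]benzene-1,3-diol], via dilithium resorcinolate TBS ether 18 (not isolated)
Conditions: LDA (commercial solution, 6 equiv), THF, −78 → 0 °C; then 3 M aq. HCl, THF, rt
Reagents that add atoms: none
Why: LDA should deprotonate each mesyl CH3 and expel the aryloxide by E1cB loss of sulfene (amide-mediated aryl mesylate cleavage) without touching the isolated Z-alkene or the silyl ether, and the following aqueous acid protonates the phenoxides and hydrolyses the secondary TBS ether with the C15–O bond intact, so the (S) configuration is retained.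

**Compound list**

1 | 1-bromo-4-chlorobutane | ClCCCCBr | starting material
2 | (S)-1,2-epoxybutane [(S)-2-ethyloxirane] | CC[C@H]1CO1 | starting material
3 | 4-chlorobutylmagnesium bromide | ClCCCC[Mg]Br | intermediate
4 | (S)-8-chlorooctan-3-ol | CC[C@H](O)CCCCCCl | intermediate
5 | (S)-tert-butyl[(8-chlorooctan-3-yl)oxy]dimethylsilane | CC[C@H](O[Si](C)(C)C(C)(C)C)CCCCCCl | intermediate
6 | (S)-tert-butyl[(8-iodooctan-3-yl)oxy]dimethylsilane | CC[C@H](O[Si](C)(C)C(C)(C)C)CCCCCI | intermediate
7 | pent-4-ynoic acid | C#CCCC(=O)O | starting material
8 | dilithium pent-4-ynoate acetylide (carboxylate–acetylide dianion) | [Li+].[Li+].[C-]#CCCC(=O)[O-] | intermediate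
9 | (S)-11-[(tert-butyldimethylsilyl)oxy]tridec-4-ynoic acid | CC[C@H](O[Si](C)(C)C(C)(C)C)CCCCCC#CCCC(=O)O | intermediate
10 | 3,5-dihydroxybenzaldehyde | O=Cc1cc(O)cc(O)c1 | starting material
11 | 5-formyl-1,3-phenylene dimethanesulfonate | O=Cc1cc(OS(C)(=O)=O)cc(OS(C)(=O)=O)c1 | intermediate
12 | (4-carboxybutyl)triphenylphosphonium bromide | [Br-].OC(=O)CCCC[P+](c1ccccc1)(c1ccccc1)c1ccccc1 | starting material
13 | sodium 5-(triphenylphosphoranylidene)pentanoate | [Na+].[O-]C(=O)CCCC=P(c1ccccc1)(c1ccccc1)c1ccccc1 | intermediate
14 | 6-[3,5-bis(methylsulfonyloxy)phenyl]hex-5-enoic acid (Z/E mixture) | OC(=O)CCCC=Cc1cc(OS(C)(=O)=O)cc(OS(C)(=O)=O)c1 | intermediate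
15 | 6-[3,5-bis(methylsulfonyloxy)phenyl]hexanoic acid | OC(=O)CCCCCc1cc(OS(C)(=O)=O)cc(OS(C)(=O)=O)c1 | intermediate
16 | 5-[(15S)-15-[(tert-butyldimethylsilyl)oxy]heptadec-8-yn-1-yl]-1,3-phenylene dimethanesulfonate | CC[C@H](O[Si](C)(C)C(C)(C)C)CCCCCC#CCCCCCCCc1cc(OS(C)(=O)=O)cc(OS(C)(=O)=O)c1 | intermediate
17 | 5-[(8Z,15S)-15-[(tert-butyldimethylsilyl)oxy]heptadec-8-en-1-yl]-1,3-phenylene dimethanesulfonate | CC[C@H](O[Si](C)(C)C(C)(C)C)CCCCC/C=C\CCCCCCCc1cc(OS(C)(=O)=O)cc(OS(C)(=O)=O)c1 | intermediate
18 | dilithium 5-[(8Z,15S)-15-[(tert-butyldimethylsilyl)oxy]heptadec-8-en-1-yl]benzene-1,3-diolate | [Li+].[Li+].CC[C@H](O[Si](C)(C)C(C)(C)C)CCCCC/C=C\CCCCCCCc1cc([O-])cc([O-])c1 | intermediate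
19 | Hansfordiol G, 5-[(8Z,15S)-15-hydroxyheptadec-8-en-1-yl]benzene-1,3-diol | CC[C@H](O)CCCCC/C=C\CCCCCCCc1cc(O)cc(O)c1 | target

**Summary**

Total step count: 10. Longest linear sequence: 7 steps (steps 1–4, then 8–10); the aryl acid branch (steps 5–7) joins at step 8.

Steps most likely to fail:

Step 8. The risks are over-oxidation at the anode (of the arene, or of the radicals to cations that end as methyl ethers or alkenes), electrode passivation, and loss of material to statistical homo-coupling. The fallback sets out from 9 and 15 and replaces the oxidative radical dimerisation by a reductive, nickel-mediated cross-coupling of activated esters. Each acid is condensed with N-hydroxyphthalimide (DIC, cat. DMAP, CH2Cl2) to give 1,3-dioxoisoindolin-2-yl (S)-11-[(tert-butyldimethylsilyl)oxy]tridec-4-ynoate F1 and 1,3-dioxoisoindolin-2-yl 6-[3,5-bis(methylsulfonyloxy)phenyl]hexanoate F2. The two esters (F2 in excess) are then joined by Ni-electrocatalytic doubly decarboxylative coupling at the cathode (NiCl2·6H2O, terpyridine ligand, AgNO3, Mg anode/RVC cathode, NMP, rt); under these conditions nothing can be oxidised and terpyridine-ligated nickel should not insert into aryl mesylates at rt. The fallback comes back to the route at 16.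

Step 4. The risks are sluggish or unselective alkylation of a poorly soluble dianion, with competing E2 of the iodide or O-alkylation of the carboxylate. The fallback sets out from 6 and does the C–C bond formation at the alcohol oxidation level. The alkoxide–acetylide dianion of pent-4-yn-1-ol (n-BuLi, THF/DMPU) is alkylated with 6 to give (S)-11-[(tert-butyldimethylsilyl)oxy]tridec-4-yn-1-ol F3. The primary alcohol is then oxidised to the acid (cat. TEMPO, PhI(OAc)2, MeCN/H2O), which leaves the silyl ether and the alkyne intact. The fallback comes back to the route at 9.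

Step 10. The risks are incomplete cleavage of the second sulfonate and base-induced side reactions (ring metalation with sulfonyl migration, or allylic deprotonation with alkene isomerisation). The fallback sets out from 16 and moves the deprotection in front of the semi-hydrogenation, using hydrolysis instead of amide base. Treatment of 16 with KOH in water/1,4-dioxane at 90 °C under argon, followed by acidification with aq. HCl at rt, should cleave both mesylates and the TBS ether at the alkyne stage, where no alkene can isomerise, giving 5-[(15S)-15-hydroxyheptadec-8-yn-1-yl]benzene-1,3-diol F4. Lindlar semi-hydrogenation of F4 (H2, Lindlar catalyst, quinoline, EtOAc) is then the last step. The fallback comes back to the route at 19.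

Further compounds
F1 | step 8 | 1,3-dioxoisoindolin-2-yl (S)-11-[(tert-butyldimethylsilyl)oxy]tridec-4-ynoate | CC[C@H](O[Si](C)(C)C(C)(C)C)CCCCCC#CCCC(=O)ON1C(=O)c2ccccc2C1=O
F2 | step 8 | 1,3-dioxoisoindolin-2-yl 6-[3,5-bis(methylsulfonyloxy)phenyl]hexanoate | CS(=O)(=O)Oc1cc(CCCCCC(=O)ON2C(=O)c3ccccc3C2=O)cc(OS(C)(=O)=O)c1
F3 | step 4 | (S)-11-[(tert-butyldimethylsilyl)oxy]tridec-4-yn-1-ol | CC[C@H](O[Si](C)(C)C(C)(C)C)CCCCCC#CCCCO
F4 | step 10 | 5-[(15S)-15-hydroxyheptadec-8-yn-1-yl]benzene-1,3-diol | CC[C@H](O)CCCCCC#CCCCCCCCc1cc(O)cc(O)c1
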